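The pitfall with a capture agent charged close to the catalyst is to read a smooth curve as proof that the order in catalyst must be one.

| setting | dusk | flask |
|---|---|---|
| starting material | 1.2 M | 1.2 M |
| second substrate | 1.8 M | 1.20 M |
| capture agent | 0.024 M | 0.0240 M |
| free catalyst | 28 mM | 28 mM |
| remark | run made earlier |  |

- dusk (time / h: target / %, starting material / %): 2.50: 20, 75; 4.00: 32, 68; 5.00: 42, 60; 8.00: 53, 47; 12.0: 64, 32; 20.0: 77, 22; 30.0: 90, 7

(readings scatter by 2 percentage points)

- no earlier run changes the charge of free catalyst; that part of a forecast is a guess

- apparent order in free catalyst when 50% of the starting material are converted (percent change of the rate of making target for one percent more free catalyst charged)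

What can the capture agent do to this flask at most? If each capture agent takes one catalyst, which no run shows, the reckoning starts from r = 0.857, the lockable share, meaning the charge of capture agent over the charge of free catalyst.

Why should the order care? Suppose a fixed amount of catalyst is locked whatever the charge, and the rate follows what stays working; then, with s the share locked at the moment one looks, the order is n, one over (one minus s), which runs from one at s = 0 up to 7.00 at s = r.

And s at half conversion, when no run varies the catalyst? My own reading comes from the dusk run, whose first-order constant reads 0.102 /h over the first 5.00 h and 0.0844 /h between 12.0 h and 30.0 h, and if that fall is lost working catalyst, s over that late stretch of the dusk run, counted against the first 5.00 h, reads about 17.3% and n about 1.21.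

Where is that weak? The late constant leans on a last reading of 7% with a scatter of 2 percentage points, its stretch starts at 12.0 h while the dusk run already reads 47% of its starting material at 8.00 h, so it lies after half conversion, and the dusk run had more second substrate than this flask, so I commit to that n with a wide margin.

The forecast also says 1.2, but on another ground, in its words: “The smooth rate argues against severe titration, but I skew upward.”

The flask gives 1.4, higher than the forecast.

    starting material + free catalyst ⇌ catalyst intermediate A (K = 1.80 /M, k = 32.0 /M/h)
    catalyst intermediate B + capture agent → trapped intermediate (k = 7.80 /M/h)
    catalyst intermediate A → free catalyst + target (k = 15.0 /h)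
    second substrate + free catalyst ⇌ catalyst intermediate B (K = 2.20 /M, k = 5.80 /M/h)
    catalyst intermediate B → free catalyst + second product (k = 3.20 /h)

Catalyst intermediate B in this flask goes on to free catalyst + second product with 3.2 /h, against 0.187 /h towards trapped intermediate at the charge of capture agent, a rate constant 17.1 times larger, yet at 0.238 d, with 50% of the starting material converted, trapped intermediate, an off-cycle form and no resting state, holds s = 27.4% of the catalyst, where n, still on the supposition of a fixed locked amount, reads 1.38. That s is 32.0% of r, and at 40.0 d the flask has 5.67% of its capture agent left, 80.9% of the catalyst trapped, as 80.9% from r says, and 19.1% free.

(The earlier runs and the new flask are simulated on assumed constants; scatter was added.)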